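Two yields and one choice between flasks were asked.

| setting | winter | north-east | south |
|---|---|---|---|
| G | 16 mM | 11 mM | 11 mM |
| J | 14.3 mM | 14.3 mM | 14.3 mM |
| temperature | 110 °C | 110 °C | 130 °C |
| remark | run made earlier |  |  |
| time |  | 2.5 h | 2.5 h |

- winter (time / min: Z / %, G / %): 2.50: 0.1, 96.6; 5.00: 0.3, 90.6; 8.00: 2.4, 86.4; 15.0: 9.2, 71.2; 30.0: 18.8, 49.2

(each reading ± 1 percentage point)

- as a solid, counted per litre of solution: J
- the numbers in the tables scatter by 1 percentage point (one standard deviation)
- candidate steps: J <-> E; Z -> X; G + E -> Q; E + Q -> D; G + E -> Z; G <-> L; E + Z -> D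
- at the start none of J is in solution
- the earlier runs do not show what temperature does; that part of a forecast is a guess

1. the best flask by amount of Z, in percent of the G charged; "all alike" if 1.5 percentage points covers them all (north-east / south / all alike)
2. amount of Z at the end, in percent of the G charged, north-east
3. amount of Z at the end, in percent of the G charged, south

In the winter run at 8.00 min, G read 86.4% and Z 2.4%, so Z lagged behind the G lost in that run. I therefore used the points of Z gained per point of G lost from 8.00 min to 30.0 min, the Z share (a differential selectivity), 0.441.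

My first doubt was that Z might already be consumed, which would make the share fall with time. It was 0.447 before 15.0 min and 0.436 after it. With 1 percentage point of scatter on each reading, the winter run showed no such fall.

The second doubt was the later attack on Z. For one E per G, G is the limiting reagent in north-east and south: by my reckoning, once each G had taken one E, the J left over came to 30.0% of the G charged. Spent wholly on Z, that put my estimate of the yield at 14.1%; spent elsewhere, it put the estimate at 44.1%. Since the two winter shares agreed within the scatter, I stayed near the higher estimate.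

Carried over to north-east as a first-order estimate, the winter decay of G, 0.0256 min⁻¹, put G at 2.15% after 2.5 h. My estimate for north-east was therefore 43.2%. Temperature was a guess, so I could not separate south from north-east.

The forecast differed from my reckoning: its slowing of Z suggested that “Z is already being consumed”, and it gave 15% for north-east, 7% for south and north-east as best.

The simulation gave 45.3% in north-east and 50.7% in south, so south was best.

    J ⇌ E, rate k1*(cs1 - [E]) while solid is left; crystals form when [E] > cs1 (solubility = 11.0 mM, k = 6.50 × 10⁻⁴ s⁻¹)
    Z → X (k = 2.20 × 10⁻⁷ s⁻¹, Ea = 129 kJ mol⁻¹)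
    G + E → Q (k = 0.0380 M⁻¹ s⁻¹, Ea = 53.0 kJ mol⁻¹)
    E + Q → D (k = 0.0130 M⁻¹ s⁻¹, Ea = 69.0 kJ mol⁻¹)
    G + E → Z (k = 0.0510 M⁻¹ s⁻¹, Ea = 53.0 kJ mol⁻¹)
    G ⇌ L (K = 0.890, k = 1.90 × 10⁻⁴ s⁻¹, Ea = 115 kJ mol⁻¹, ΔH = −62.0 kJ mol⁻¹)
    E + Z → D (k = 0.00150 M⁻¹ s⁻¹, Ea = 71.0 kJ mol⁻¹)
    (constants at 110 °C)

The Z share times the G gone gives 41.6% for north-east, where 5.6% of G was left. It gives 29.9% for the same charge read at 40 min, which held 26.1%. In north-east at 0.371 h, G went to Z faster than to Q, by a factor of 1.3. Counted on E, that ratio stood at 1.3 at 2.50 h, when north-east held 45.3% of Z and 23.6% of Q.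

The runs were computed with made-up constants, and the scatter is random.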